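## Retrosynthetic overview

1. The oxirane goes in last, by tartrate-controlled (Sharpless) epoxidation of the (Z)-1,2-alkene of a macrocyclic 3,10-diol.
2. The ten-membered carbocycle is closed by ring-closing metathesis (C1=C2) of a bis(vinyl carbinol); the C-3 carbinol comes from an asymmetric Nozaki–Hiyama–Kishi coupling of a (Z)-alkenyl iodide with acrolein.
3. The cis-fused α-methylene-γ-lactone (C6–C7 bond, C-6 and C-7) comes from an indium Barbier allylation of (Z)-3-iodobut-2-enal with a (Z)-2-(bromomethyl)enoate, then lactonization; the angelate is put on C-8 after N–O cleavage.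
4. The bromide comes from Baylis–Hillman reaction and allylic transposition of an α-oxyaminated aldehyde made from (R)-linalool (C-10 from the chiral pool, C-8 by organocatalysis).
5. Ring order: γ-lactone (step 8), carbocycle (step 12), oxirane (step 13).

Assumption: positions are numbered as in germacranolides (ring C-1 to C-10, lactone C-6/C-7/C-11/C-12, exocyclic C-13, methyl C-14 on C-10, methyl C-15 on C-4); for each chiral catalyst or ligand, the enantiomer named is the one taken to give the configuration drawn, and its antipode is used if the sense proves opposite; building blocks that bring carbon into the product are numbered as reactants, other atom donors stand on the reagent line.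

## Route

Step 1
Reactants: 1 (R)-(−)-linalool
Product: 2 (3R)-3,7-dimethyl-3-(triethylsilyloxy)octa-1,6-diene
Conditions: TESOTf, 2,6-lutidine, CH2Cl2, −78 to 0 °C
Reagents that add atoms: triethylsilyl trifluoromethanesulfonate, CC[Si](CC)(CC)OS(=O)(=O)C(F)(F)F
Why: Silylation of the hindered tertiary alcohol with the silyl triflate masks the hydroxyl so that the aldehyde of step 2 cannot close to a lactol; the C-10 stereocentre comes from the chiral pool and is not touched.

Step 2
Reactants: 2 (3R)-3,7-dimethyl-3-(triethylsilyloxy)octa-1,6-diene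
Product: 4 (4R)-4-methyl-4-(triethylsilyloxy)hex-5-enal, via ozonide 3 (not isolated)
Conditions: O3 (1 equiv, Sudan Red 7B end point), CH2Cl2, −78 °C; then Me2S, −78 °C to rt
Reagents that add atoms: ozone, [O-][O+]=O
Why: Chemoselective ozonolysis, in which the electron-rich trisubstituted alkene is cleaved far faster than the vinyl group on the fully substituted carbon, followed by reductive work-up to the aldehyde.

Step 3
Reactants: 4 (4R)-4-methyl-4-(triethylsilyloxy)hex-5-enal
Product: 5 (2S,4R)-4-methyl-2-[(2,2,6,6-tetramethylpiperidin-1-yl)oxy]-4-(triethylsilyloxy)hex-5-enal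
Conditions: TEMPO (1.2 equiv), CuCl2·2H2O (10 mol %), (5S)-5-benzyl-2,2,3-trimethylimidazolidin-4-one·TFA (20 mol %), air, acetone, −10 °C
Reagents that add atoms: TEMPO, CC1(C)CCCC(C)(C)N1[O]
Why: Organocatalytic enantioselective α-oxyamination (enamine catalysis with CuCl2/air turnover), in which the imidazolidinone shields one enamine face so that TEMPO adds to give the (2S) centre, the future C-8, independently of the remote C-10 centre.

Step 4
Reactants: 5 (2S,4R)-4-methyl-2-[(2,2,6,6-tetramethylpiperidin-1-yl)oxy]-4-(triethylsilyloxy)hex-5-enal; 6 methyl acrylate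
Product: 7 methyl (4S,6R)-3-hydroxy-6-methyl-2-methylidene-4-[(2,2,6,6-tetramethylpiperidin-1-yl)oxy]-6-(triethylsilyloxy)oct-7-enoate (C-3 epimer mixture)
Conditions: 6 (5 equiv), DABCO (0.5 equiv), MeOH, rt, 3–5 d
Reagents that add atoms: none
Why: Morita–Baylis–Hillman reaction of the activated α-oxy aldehyde with the acrylate; the new carbinol centre is unselective and is erased in step 5.

Step 5
Reactants: 7 methyl (4S,6R)-3-hydroxy-6-methyl-2-methylidene-4-[(2,2,6,6-tetramethylpiperidin-1-yl)oxy]-6-(triethylsilyloxy)oct-7-enoate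
Product: 8 methyl (2Z,4S,6R)-2-(bromomethyl)-6-methyl-4-[(2,2,6,6-tetramethylpiperidin-1-yl)oxy]-6-(triethylsilyloxy)octa-2,7-dienoate
Conditions: NBS, Me2S, CH2Cl2, 0 °C to rt
Reagents that add atoms: N-bromosuccinimide, O=C1CCC(=O)N1Br
Why: Corey–Kim-type activation of the allylic alcohol followed by SN2′ attack of bromide with allylic transposition gives the thermodynamically favoured (Z)-2-(bromomethyl)enoate (ester trans to the chain) and leaves C-8 untouched.

Step 6
Reactants: 9 but-2-yn-1-ol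
Product: 11 (2Z)-3-iodobut-2-en-1-ol, via alkenylalanate 10 (not isolated)
Conditions: NaAlH2(OCH2CH2OCH3)2, THF, 0 °C to rt; then I2, THF, −78 °C to rt
Reagents that add atoms: iodine, II
Why: Hydroxyl-directed trans-hydroalumination of the propargylic alcohol places aluminium at C-3 cis to the CH2O group in a five-membered alanate, and iodinolysis with retention gives the (Z)-alkenyl iodide.

Step 7
Reactants: 11 (2Z)-3-iodobut-2-en-1-ol
Product: 12 (2Z)-3-iodobut-2-enal
Conditions: MnO2 (15 equiv), CH2Cl2, rt; used at once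
Reagents that add atoms: none
Why: Allylic alcohol oxidation on the MnO2 surface under neutral conditions gives the enal without Z/E isomerisation.

Step 8
Reactants: 8 methyl (2Z,4S,6R)-2-(bromomethyl)-6-methyl-4-[(2,2,6,6-tetramethylpiperidin-1-yl)oxy]-6-(triethylsilyloxy)octa-2,7-dienoate; 12 (2Z)-3-iodobut-2-enal
Product: 14 (4S,5R)-5-[(1Z)-2-iodoprop-1-en-1-yl]-4-[(1S,3R)-3-methyl-1-[(2,2,6,6-tetramethylpiperidin-1-yl)oxy]-3-(triethylsilyloxy)pent-4-en-1-yl]-3-methylideneoxolan-2-one, via hydroxy ester 13 (not isolated)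
Conditions: In powder (1.5 equiv), THF/H2O 1:1, rt; then PPTS (cat.), CH2Cl2, rt
Reagents that add atoms: none
Why: Indium Barbier allylation through a chair transition state of the (Z)-allylindium gives the syn homoallylic alcohol (hence the cis lactone, C-6/C-7), the aldehyde adding to the allyl face anti to the C-8–O bond with H-8 eclipsing the alkene (allylic strain), and mild acid then closes the γ-lactone.

Step 9
Reactants: 14 (4S,5R)-5-[(1Z)-2-iodoprop-1-en-1-yl]-4-[(1S,3R)-3-methyl-1-[(2,2,6,6-tetramethylpiperidin-1-yl)oxy]-3-(triethylsilyloxy)pent-4-en-1-yl]-3-methylideneoxolan-2-one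
Product: 15 (4R,5R)-4-[(1S,3R)-1,3-dihydroxy-3-methylpent-4-en-1-yl]-5-[(1Z)-2-iodoprop-1-en-1-yl]-3-methylideneoxolan-2-one
Conditions: Zn dust, AcOH/THF/H2O 3:1:1, 50 °C
Reagents that add atoms: none
Why: Reductive N–O cleavage of the alkoxyamine by zinc in acetic acid frees the C-8 hydroxyl while the warm aqueous acid hydrolyses the tertiary triethylsilyl ether, and no stereocentre is involved.

Step 10
Reactants: 15 (4R,5R)-4-[(1S,3R)-1,3-dihydroxy-3-methylpent-4-en-1-yl]-5-[(1Z)-2-iodoprop-1-en-1-yl]-3-methylideneoxolan-2-one; 16 angelic acid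
Product: 17 (1S,3R)-3-hydroxy-1-[(2R,3R)-2-[(1Z)-2-iodoprop-1-en-1-yl]-4-methylidene-5-oxooxolan-3-yl]-3-methylpent-4-en-1-yl (2Z)-2-methylbut-2-enoate
Conditions: 16, 2,4,6-trichlorobenzoyl chloride, Et3N, toluene, rt; then 15, toluene, 80 °C (no DMAP)
Reagents that add atoms: none
Why: Yamaguchi-type esterification through the preformed mixed anhydride acylates only the secondary C-8 hydroxyl (the tertiary one is inert) and, without a nucleophilic catalyst, keeps the (Z)-geometry of the angelate.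

Step 11
Reactants: 17 (1S,3R)-3-hydroxy-1-[(2R,3R)-2-[(1Z)-2-iodoprop-1-en-1-yl]-4-methylidene-5-oxooxolan-3-yl]-3-methylpent-4-en-1-yl (2Z)-2-methylbut-2-enoate; 18 acrolein
Product: 19 (1S,3R)-3-hydroxy-1-[(2S,3R)-2-[(1Z,3S)-3-hydroxy-2-methylpenta-1,4-dien-1-yl]-4-methylidene-5-oxooxolan-3-yl]-3-methylpent-4-en-1-yl (2Z)-2-methylbut-2-enoate
Conditions: CrCl2 (4 equiv), (R)-N-[2-(4-isopropyl-4,5-dihydro-1,3-oxazol-2-yl)-6-methylphenyl]methanesulfonamide (4.4 equiv), Et3N (4.4 equiv), NiCl2 (5 mol %), 18 (3 equiv), THF, rt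
Reagents that add atoms: none
Why: Nozaki–Hiyama–Kishi coupling, in which the alkenyl iodide is passed via nickel to chromium with retention of the (Z)-geometry and adds to acrolein, the chiral sulfonamide ligand on chromium selecting the aldehyde face to give the (3S) carbinol.

Step 12
Reactants: 19 (1S,3R)-3-hydroxy-1-[(2S,3R)-2-[(1Z,3S)-3-hydroxy-2-methylpenta-1,4-dien-1-yl]-4-methylidene-5-oxooxolan-3-yl]-3-methylpent-4-en-1-yl (2Z)-2-methylbut-2-enoate
Product: 20 (1Z,3S,4Z,6S,7R,8S,10R)-8-angeloyloxy-3,10-dihydroxygermacra-1,4,11(13)-trien-12,6-olide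
Conditions: first-generation Grubbs catalyst RuCl2(PCy3)2(=CHPh) (20 mol %, in portions), 1,4-benzoquinone (10 mol %), CH2Cl2 (1 mM), 40 °C
Reagents that add atoms: none
Why: Ring-closing metathesis of the two monosubstituted vinyl carbinols (this catalyst leaves the electron-poor methylene lactone, the angelate and the trisubstituted alkene alone) closes the ten-membered ring, in which only the (Z)-1,2-alkene is accessible.

Step 13
Reactants: 20 (1Z,3S,4Z,6S,7R,8S,10R)-8-angeloyloxy-3,10-dihydroxygermacra-1,4,11(13)-trien-12,6-olide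
Product: 21 (1R,2R,3R,4Z,6S,7R,8S,10R)-8-angeloyloxy-1,2-epoxy-3,10-dihydroxygermacra-4,11(13)-dien-12,6-olide (CNP0351240.3)
Conditions: Ti(OiPr)4 (0.3 equiv), D-(−)-diisopropyl tartrate (0.36 equiv), TBHP (2 equiv, in decane), 4 Å MS, CH2Cl2, −20 °C
Reagents that add atoms: tert-butyl hydroperoxide, CC(C)(C)OO
Why: Sharpless epoxidation directed by the secondary C-3 hydroxyl, for which the 1,2-alkene is the matched olefin with the D-tartrate (the 4,5-alkene is mismatched and the tertiary hydroxyl does not bind), so that oxygen is delivered erythro to C-3 and gives the (1R,2R)-cis-epoxide.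

## Compound list

1 | (R)-(−)-linalool, (3R)-3,7-dimethylocta-1,6-dien-3-ol | C=C[C@](C)(O)CCC=C(C)C | starting material
2 | (3R)-3,7-dimethyl-3-(triethylsilyloxy)octa-1,6-diene | C=C[C@](C)(O[Si](CC)(CC)CC)CCC=C(C)C | intermediate
3 | ozonide, 3,3-dimethyl-5-[(3R)-3-methyl-3-(triethylsilyloxy)pent-4-en-1-yl]-1,2,4-trioxolane | C=C[C@](C)(O[Si](CC)(CC)CC)CCC1OOC(C)(C)O1 | intermediate
4 | (4R)-4-methyl-4-(triethylsilyloxy)hex-5-enal | C=C[C@](C)(O[Si](CC)(CC)CC)CCC=O | intermediate
5 | (2S,4R)-4-methyl-2-[(2,2,6,6-tetramethylpiperidin-1-yl)oxy]-4-(triethylsilyloxy)hex-5-enal | C=C[C@](C)(O[Si](CC)(CC)CC)C[C@H](ON1C(C)(C)CCCC1(C)C)C=O | intermediate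
6 | methyl acrylate | C=CC(=O)OC | starting material
7 | methyl (4S,6R)-3-hydroxy-6-methyl-2-methylidene-4-[(2,2,6,6-tetramethylpiperidin-1-yl)oxy]-6-(triethylsilyloxy)oct-7-enoate (C-3 epimer mixture) | C=C[C@](C)(O[Si](CC)(CC)CC)C[C@H](ON1C(C)(C)CCCC1(C)C)C(O)C(=C)C(=O)OC | intermediate
8 | methyl (2Z,4S,6R)-2-(bromomethyl)-6-methyl-4-[(2,2,6,6-tetramethylpiperidin-1-yl)oxy]-6-(triethylsilyloxy)octa-2,7-dienoate | C=C[C@](C)(O[Si](CC)(CC)CC)C[C@H](ON1C(C)(C)CCCC1(C)C)/C=C(\CBr)C(=O)OC | intermediate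
9 | but-2-yn-1-ol | CC#CCO | starting material
10 | alkenylalanate, sodium 2,2-bis(2-methoxyethoxy)-3-methyl-2,5-dihydro-1,2-oxaaluminol-2-uide | CC1=CCO[Al-]1(OCCOC)OCCOC.[Na+] | intermediate
11 | (2Z)-3-iodobut-2-en-1-ol | C/C(I)=C/CO | intermediate
12 | (2Z)-3-iodobut-2-enal | C/C(I)=C/C=O | intermediate
13 | hydroxy ester, methyl (3S,4R,5Z)-4-hydroxy-6-iodo-2-methylidene-3-[(1S,3R)-3-methyl-1-[(2,2,6,6-tetramethylpiperidin-1-yl)oxy]-3-(triethylsilyloxy)pent-4-en-1-yl]hept-5-enoate | C=C(C(=O)OC)[C@@H]([C@@H](O)/C=C(/C)I)[C@@H](ON1C(C)(C)CCCC1(C)C)C[C@@](C)(O[Si](CC)(CC)CC)C=C | intermediate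
14 | (4S,5R)-5-[(1Z)-2-iodoprop-1-en-1-yl]-4-[(1S,3R)-3-methyl-1-[(2,2,6,6-tetramethylpiperidin-1-yl)oxy]-3-(triethylsilyloxy)pent-4-en-1-yl]-3-methylideneoxolan-2-one | C=C1C(=O)O[C@@H](/C=C(/C)I)[C@H]1[C@@H](ON2C(C)(C)CCCC2(C)C)C[C@@](C)(O[Si](CC)(CC)CC)C=C | intermediate
15 | (4R,5R)-4-[(1S,3R)-1,3-dihydroxy-3-methylpent-4-en-1-yl]-5-[(1Z)-2-iodoprop-1-en-1-yl]-3-methylideneoxolan-2-one | C=C1C(=O)O[C@@H](/C=C(/C)I)[C@H]1[C@@H](O)C[C@@](C)(O)C=C | intermediate
16 | angelic acid, (2Z)-2-methylbut-2-enoic acid | C/C=C(/C)C(=O)O | starting material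
17 | (1S,3R)-3-hydroxy-1-[(2R,3R)-2-[(1Z)-2-iodoprop-1-en-1-yl]-4-methylidene-5-oxooxolan-3-yl]-3-methylpent-4-en-1-yl (2Z)-2-methylbut-2-enoate | C=C1C(=O)O[C@@H](/C=C(/C)I)[C@H]1[C@@H](OC(=O)/C(C)=C\C)C[C@@](C)(O)C=C | intermediate
18 | acrolein | C=CC=O | starting material
19 | (1S,3R)-3-hydroxy-1-[(2S,3R)-2-[(1Z,3S)-3-hydroxy-2-methylpenta-1,4-dien-1-yl]-4-methylidene-5-oxooxolan-3-yl]-3-methylpent-4-en-1-yl (2Z)-2-methylbut-2-enoate | C=C1C(=O)O[C@@H](/C=C(/C)[C@@H](O)C=C)[C@H]1[C@@H](OC(=O)/C(C)=C\C)C[C@@](C)(O)C=C | intermediate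
20 | (1Z,3S,4Z,6S,7R,8S,10R)-8-angeloyloxy-3,10-dihydroxygermacra-1,4,11(13)-trien-12,6-olide | C=C1C(=O)O[C@H]2/C=C(/C)[C@@H](O)/C=C\[C@](C)(O)C[C@H](OC(=O)/C(C)=C\C)[C@@H]12 | intermediate
21 | (1R,2R,3R,4Z,6S,7R,8S,10R)-8-angeloyloxy-1,2-epoxy-3,10-dihydroxygermacra-4,11(13)-dien-12,6-olide | C=C1C(=O)O[C@H]2/C=C(/C)[C@@H](O)[C@H]3O[C@H]3[C@](C)(O)C[C@H](OC(=O)/C(C)=C\C)[C@@H]12 | target

## Step count and risks

Total step count: 13. Longest linear sequence: 11 steps (steps 1–5 and 8–13, from 1 to 21); steps 6–7 make the second fragment.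

The three steps most likely to fail:

Step 8, facial sense of the Barbier allylation. The syn (cis-lactone) outcome is reliable for (Z)-2-(bromomethyl)enoates, but the face chosen relative to the C-8 oxygen rests on a model (attack anti to the C–O bond). If the allylindium adds on the other face, C-6 and C-7 come out with the wrong absolute sense. The fallback sets out from 4 and comes back at 17. The antipodal imidazolidinone in the oxyamination gives the (2R)-oxyaminated aldehyde F1. The same Baylis–Hillman and bromination operations carry it to the (4R)-Baylis–Hillman adduct F2 and the (4R)-allyl bromide F3. The indium reaction with 12 then gives, via the 8-epi hydroxy ester F4, the 8-epi lactone F5 with the required C-6 and C-7 centres. Zn/AcOH gives the 8-epi diol F6. A Mitsunobu esterification of F6 with 16 (PPh3, DIAD, toluene, 0 °C) inverts C-8 while putting on the angelate and gives 17.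

Step 12, closure of the strained ten-membered ring. The first-generation catalyst may be too weak for it, and the more active second-generation catalysts would also engage the methylene lactone (six- or seven-membered ring closure onto C-11). The fallback sets out from 19 and comes back at 20. The methylene lactone is masked by conjugate addition of Me2NH (THF, 0 °C) to give the 13-dimethylamino-11,13-dihydro adduct F7. This is cyclised as its TsOH salt with second-generation Hoveyda–Grubbs catalyst RuCl2(H2IMes)(=CH-C6H4-2-OiPr) in toluene at 80 °C to the macrocyclic amine F8. MeI gives the methiodide F9, and NaHCO3 eliminates trimethylamine to restore the methylene lactone, giving 20.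

Step 13, rate and selectivity of the epoxidation. A (Z)-allylic alcohol with a fully substituted cis neighbour is a slow Sharpless substrate, and the 4,5-alkene is also allylic to the C-3 hydroxyl.

Further compounds

F1 | step 8 | (2R,4R)-4-methyl-2-[(2,2,6,6-tetramethylpiperidin-1-yl)oxy]-4-(triethylsilyloxy)hex-5-enal | C=C[C@](C)(O[Si](CC)(CC)CC)C[C@@H](ON1C(C)(C)CCCC1(C)C)C=O
F2 | step 8 | methyl (4R,6R)-3-hydroxy-6-methyl-2-methylidene-4-[(2,2,6,6-tetramethylpiperidin-1-yl)oxy]-6-(triethylsilyloxy)oct-7-enoate (C-3 epimer mixture) | C=C[C@](C)(O[Si](CC)(CC)CC)C[C@@H](ON1C(C)(C)CCCC1(C)C)C(O)C(=C)C(=O)OC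
F3 | step 8 | methyl (2Z,4R,6R)-2-(bromomethyl)-6-methyl-4-[(2,2,6,6-tetramethylpiperidin-1-yl)oxy]-6-(triethylsilyloxy)octa-2,7-dienoate | C=C[C@](C)(O[Si](CC)(CC)CC)C[C@@H](ON1C(C)(C)CCCC1(C)C)/C=C(\CBr)C(=O)OC
F4 | step 8 | methyl (3S,4R,5Z)-4-hydroxy-6-iodo-2-methylidene-3-[(1R,3R)-3-methyl-1-[(2,2,6,6-tetramethylpiperidin-1-yl)oxy]-3-(triethylsilyloxy)pent-4-en-1-yl]hept-5-enoate | C=C(C(=O)OC)[C@@H]([C@@H](O)/C=C(/C)I)[C@H](ON1C(C)(C)CCCC1(C)C)C[C@@](C)(O[Si](CC)(CC)CC)C=C
F5 | step 8 | (4S,5R)-5-[(1Z)-2-iodoprop-1-en-1-yl]-4-[(1R,3R)-3-methyl-1-[(2,2,6,6-tetramethylpiperidin-1-yl)oxy]-3-(triethylsilyloxy)pent-4-en-1-yl]-3-methylideneoxolan-2-one | C=C1C(=O)O[C@@H](/C=C(/C)I)[C@H]1[C@H](ON2C(C)(C)CCCC2(C)C)C[C@@](C)(O[Si](CC)(CC)CC)C=C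
F6 | step 8 | (4R,5R)-4-[(1R,3R)-1,3-dihydroxy-3-methylpent-4-en-1-yl]-5-[(1Z)-2-iodoprop-1-en-1-yl]-3-methylideneoxolan-2-one | C=C1C(=O)O[C@@H](/C=C(/C)I)[C@H]1[C@H](O)C[C@@](C)(O)C=C
F7 | step 12 | 13-dimethylamino-11,13-dihydro adduct of 19 (C-11 epimer mixture) | CN(C)CC1C(=O)O[C@@H](/C=C(/C)[C@@H](O)C=C)[C@H]1[C@@H](OC(=O)/C(C)=C\C)C[C@@](C)(O)C=C
F8 | step 12 | 13-dimethylamino-11,13-dihydro derivative of 20 (C-11 epimer mixture) | CN(C)CC1C(=O)O[C@H]2/C=C(/C)[C@@H](O)/C=C\[C@](C)(O)C[C@H](OC(=O)/C(C)=C\C)[C@@H]12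
F9 | step 12 | N-methyl ammonium iodide of F8 | C[N+](C)(C)CC1C(=O)O[C@H]2/C=C(/C)[C@@H](O)/C=C\[C@](C)(O)C[C@H](OC(=O)/C(C)=C\C)[C@@H]12.[I-]
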